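The runs stem from a simulated flask for an exercise; noise was put on by code.

The oak run turns slow long before its substrate, the limiting reagent, is accounted for. Target climbs at 0.0171 M min⁻¹ up to 0.91 min but at 0.00300 M min⁻¹ over the last stretch, slower, though at 6.3 min target equals just 30.6% of the substrate charged.

| flask | substrate | partner | catalyst | time |
|---|---|---|---|---|
| oak | 0.150 M | 0.375 M | 0.00450 M |  |
| alder | 0.0750 M | 0.300 M | 0.00450 M |  |
| birch | 0.150 M | 0.750 M | 0.00450 M |  |
| cedar | 0.220 M | 0.375 M | 0.00450 M |  |
| elm | 0.310 M | 0.375 M | 0.00450 M | 6.3 min |

| run | time / min | [target] / M |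
|---|---|---|
| oak run | 0.25 | 0.0042 |
| oak run | 0.48 | 0.0067 |
| oak run | 0.91 | 0.0156 |
| oak run | 1.7 | 0.0239 |
| oak run | 3.3 | 0.0369 |
| oak run | 6.3 | 0.0459 |
| alder run | 0.25 | 0.0024 |
| alder run | 0.48 | 0.0022 |
| alder run | 0.91 | 0.0080 |
| alder run | 1.7 | 0.0120 |
| alder run | 3.3 | 0.0179 |
| alder run | 6.3 | 0.0238 |
| birch run | 0.25 | 0.0049 |
| birch run | 0.48 | 0.0120 |
| birch run | 0.91 | 0.0203 |
| birch run | 1.7 | 0.0314 |
| birch run | 3.3 | 0.0442 |
| birch run | 6.3 | 0.0550 |
| cedar run | 0.25 | 0.0080 |
| cedar run | 0.48 | 0.0131 |
| cedar run | 0.91 | 0.0230 |
| cedar run | 1.7 | 0.0344 |
| cedar run | 3.3 | 0.0482 |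
| cedar run | 6.3 | 0.0579 |

(standard deviation of a reading: 0.001 M)

- the power of [partner] that the first rate follows, about the charge of the oak run; measure it at two percent of substrate made into target
- the power of [substrate] that the first rate follows, about the charge of the oak run; measure it at two percent of substrate made into target (one fixed amount of target, the same in the runs compared)
- target in the elm run at 6.3 min, as a share of the substrate charged

- Overall: substrate + partner -> target, with catalyst as catalyst.
- Constant volume, constant temperature.
- A reading of a species includes what of it is bound.
- An order is taken over about fifteen percent of the charge, up and down.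

So early readings must serve for the first rate, and late readings for the elm run. Reckoned the same way, the cedar run gives 0.0253 M min⁻¹ and the birch run 0.0223 M min⁻¹. My power of substrate is therefore 1.01. My power of partner is 0.380, which I hold to be a low reading, since it spans a doubling and a bending curve.

Late target follows the charge less steeply. From oak to cedar, at equal partner and equal clock, I divide the logarithm of the ratio of late targets by the logarithm of the ratio of substrate charges, and get 0.606. This is the yield power, and it belongs to the clock reading of 6.3 min, the time asked of the elm run: at 0.91 min the same division gives 1.01. Carried from cedar to elm, it gives 0.0713 M, or 23.0% of the elm charge.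

The weak link is that this power rests on two readings. Their scatter gives it a standard deviation of 0.0726, which moves the elm share by 0.57 percentage points, so I commit to my number.

The forecast gives 0.5 for partner, 0.9 for substrate and 22.2% for elm, whose late yields it sees “rise ever less steeply with substrate”. That share stands 0.8 points under mine.

The flask gives 0.56, 1.0 and 23.2%.

    catalyst + substrate ⇌ catalyst-substrate complex (61.20 M⁻¹ min⁻¹, 133.2 min⁻¹)
    catalyst-substrate complex + partner → target + catalyst (335.4 M⁻¹ min⁻¹)
    2 substrate → homo dimer (0.5190 M⁻¹ min⁻¹)
    target → decomposed product (0.08700 min⁻¹)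

The elm result puts the yield power from cedar at 0.635, against 1.0 for the first rate. The homo dimer and the decomposed product together hold down target in the elm run: it reaches 36.4% without the first and 32.6% without the second, while the first-rate power stays at 1.0 and 0.99. The late oak and cedar readings already hold those losses. Carried from oak down to alder, with the late partner power 0.261, the yield power gives 0.0284 M against the alder reading of 0.0238 M.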